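**Plan**

- Retrosynthesis: after removal of the two phenol protecting groups, ring B is cut at C1'–C2' and C5'–C6' into a 2-ethynylchromone and a 1-amino-2-methoxy-3-silyloxybutadiene. The alkyne is cut from C2 (coupling to a 2-iodochromone), ring C at O1–C2/C2–C3 (one carbon from DMF dimethyl acetal) and at C4–C4a (aryllithium plus a methoxyacetyl amide).
- Ring A goes back to methyl 3,5-dihydroxy-4-methoxybenzoate; its ester carbon is exchanged for the future 5-oxygen by Baeyer–Villiger oxidation.
- Forward order: ring A is functionalised (steps 1–8), ring C is closed (step 9), the ethynyl group is placed on C2 (steps 10–12), ring B is built last by cycloaddition and loss of dimethylamine (step 15), and one deprotection follows.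
- Enabling feature: ring B carries 4'-OH para and 3'-OMe meta to C1', which is the oxygen pattern of C3 and C2 of the diene. C1' sits on C2 of ring C, so the alkyne that supplies C1' and C6' is polarised through C2=C3–C4=O.
- Stereochemistry: the target has no stereocentre. The only stereo-element carried is the Z enamine geometry of the diene; the one sp3 centre made in the cycloaddition is erased on aromatisation.

Key step: step 15

Assumption: aminomethylenation of methoxyacetone by DMF dimethyl acetal is taken to occur at the methoxy-bearing CH2 (the more acidic site), as diene 24 requires.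

**Route**

Step 1
Reactants: 1 methyl 3,5-dihydroxy-4-methoxybenzoate
Product: 2 methyl 3,5-bis(benzyloxy)-4-methoxybenzoate
Conditions: BnBr, K2CO3, DMF, 60 °C
Reagents that add atoms: benzyl bromide, BrCc1ccccc1
Why: Williamson etherification of both phenols under carbonate conditions should leave the methyl ester untouched.

Step 2
Reactants: 2 methyl 3,5-bis(benzyloxy)-4-methoxybenzoate
Product: 3 [3,5-bis(benzyloxy)-4-methoxyphenyl]methanol
Conditions: LiAlH4, THF, 0 °C to rt
Reagents that add atoms: none
Why: Hydride reduction of an aryl ester to the benzylic alcohol is routine and benzyl ethers are inert to it.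

Step 3
Reactants: 3 [3,5-bis(benzyloxy)-4-methoxyphenyl]methanol
Product: 4 3,5-bis(benzyloxy)-4-methoxybenzaldehyde
Conditions: MnO2, CH2Cl2, rt
Reagents that add atoms: none
Why: MnO2 oxidises electron-rich benzylic alcohols to aldehydes and stops there.

Step 4
Reactants: 4 3,5-bis(benzyloxy)-4-methoxybenzaldehyde
Product: 6 3,5-bis(benzyloxy)-4-methoxyphenol, via aryl formate 5 (not isolated)
Conditions: mCPBA, CH2Cl2, 0 °C to rt; aq. NaHCO3 wash; then K2CO3 (cat.), MeOH, rt
Reagents that add atoms: 3-chloroperoxybenzoic acid (mCPBA), O=C(OO)c1cccc(Cl)c1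
Why: In this Baeyer–Villiger (Dakin-type) oxidation the electron-rich aryl group, activated by the para methoxy group, should migrate in preference to hydrogen, and methanolysis of the formate frees the phenol.

Step 5
Reactants: 6 3,5-bis(benzyloxy)-4-methoxyphenol
Product: 7 1,3-bis(benzyloxy)-2-methoxy-5-(methoxymethoxy)benzene
Conditions: NaH, MOMCl, THF, 0 °C to rt
Reagents that add atoms: chloromethyl methyl ether (MOMCl), COCCl
Why: Alkylation of the sodium phenoxide installs the MOM acetal, which serves first as the directing group for lithiation and later as the acid-labile protection of the 5-oxygen.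

Step 6
Reactants: 7 1,3-bis(benzyloxy)-2-methoxy-5-(methoxymethoxy)benzene; 8 N,2-dimethoxy-N-methylacetamide
Product: 10 1-[2,4-bis(benzyloxy)-3-methoxy-6-(methoxymethoxy)phenyl]-2-methoxyethan-1-one, via aryllithium 9 (not isolated)
Conditions: n-BuLi, THF, 0 °C; then 8, −78 °C to 0 °C; H2O
Reagents that add atoms: none
Why: Directed ortho-metalation should occur at the position flanked by OMOM and OBn (the two such positions are equivalent by symmetry), and the Weinreb ketone synthesis stops at the ketone because the chelated tetrahedral adduct survives until quench.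

Step 7
Reactants: 10 1-[2,4-bis(benzyloxy)-3-methoxy-6-(methoxymethoxy)phenyl]-2-methoxyethan-1-one
Product: 11 1-[2,4-dihydroxy-3-methoxy-6-(methoxymethoxy)phenyl]-2-methoxyethan-1-one
Conditions: H2 (1 atm), Pd/C, EtOAc, rt
Reagents that add atoms: none
Why: Hydrogenolysis removes both benzyl ethers under neutral conditions that should spare the MOM acetal and the hindered aryl ketone.

Step 8
Reactants: 11 1-[2,4-dihydroxy-3-methoxy-6-(methoxymethoxy)phenyl]-2-methoxyethan-1-one
Product: 12 1-[2-hydroxy-3-methoxy-6-(methoxymethoxy)-4-(3-methylbut-2-en-1-yloxy)phenyl]-2-methoxyethan-1-one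
Conditions: prenyl bromide (1.05 equiv), K2CO3, acetone, 50 °C
Reagents that add atoms: 1-bromo-3-methylbut-2-ene (prenyl bromide), CC(C)=CCBr
Why: Williamson alkylation should take place only at the 4-OH, which is para to the carbonyl and free, whereas the 2-OH is tied up in a hydrogen bond to the ketone.

Step 9
Reactants: 12 1-[2-hydroxy-3-methoxy-6-(methoxymethoxy)-4-(3-methylbut-2-en-1-yloxy)phenyl]-2-methoxyethan-1-one; 13 N,N-dimethylformamide dimethyl acetal
Product: 15 3,8-dimethoxy-5-(methoxymethoxy)-7-(3-methylbut-2-en-1-yloxy)-4H-chromen-4-one, via enaminone 14 (not isolated)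
Conditions: 13, PhMe, 95 °C; then AcOH, rt
Reagents that add atoms: none
Why: Aminomethylenation of the α-methoxy methylene gives an enaminone whose β-carbon is attacked by the neighbouring phenol with loss of dimethylamine, the amide-acetal chromone synthesis used for isoflavones from deoxybenzoins.

Step 10
Reactants: 15 3,8-dimethoxy-5-(methoxymethoxy)-7-(3-methylbut-2-en-1-yloxy)-4H-chromen-4-one
Product: 17 2-iodo-3,8-dimethoxy-5-(methoxymethoxy)-7-(3-methylbut-2-en-1-yloxy)-4H-chromen-4-one, via chromon-2-ylzinc chloride 16 (not isolated)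
Conditions: TMPZnCl·LiCl, THF, 25 °C; then I2, 0 °C
Reagents that add atoms: iodine, II
Why: With C3 blocked, the C2–H next to O1 and β to C4=O is the most acidic C–H, so this mild amide base should zincate it without touching arene C6–H or opening the pyranone (directed metalation, then iodolysis).

Step 11
Reactants: 17 2-iodo-3,8-dimethoxy-5-(methoxymethoxy)-7-(3-methylbut-2-en-1-yloxy)-4H-chromen-4-one; 18 trimethylsilylacetylene
Product: 19 3,8-dimethoxy-5-(methoxymethoxy)-7-(3-methylbut-2-en-1-yloxy)-2-[(trimethylsilyl)ethynyl]-4H-chromen-4-one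
Conditions: 18, Pd(PPh3)2Cl2 (cat.), CuI (cat.), Et3N, THF, rt
Reagents that add atoms: none
Why: In this Sonogashira coupling the C2–I bond is a vinylogous acyl iodide, so oxidative addition to zerovalent palladium should be fast at room temperature.

Step 12
Reactants: 19 3,8-dimethoxy-5-(methoxymethoxy)-7-(3-methylbut-2-en-1-yloxy)-2-[(trimethylsilyl)ethynyl]-4H-chromen-4-one
Product: 20 2-ethynyl-3,8-dimethoxy-5-(methoxymethoxy)-7-(3-methylbut-2-en-1-yloxy)-4H-chromen-4-one
Conditions: Bu4NF, AcOH, THF, −20 °C to 0 °C
Reagents that add atoms: none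
Why: Fluoride cleaves the C–Si bond and acetic acid protonates the acetylide at once, keeping the medium non-basic so that nothing adds to C2 or to the activated alkyne (alkynylsilane desilylation).

Step 13
Reactants: 21 methoxyacetone; 13 N,N-dimethylformamide dimethyl acetal
Product: 22 (3Z)-4-(dimethylamino)-3-methoxybut-3-en-2-one
Conditions: 13 (1.2 equiv), neat, 100 °C
Reagents that add atoms: none
Why: Enaminone formation with an amide acetal should take place at the more acidic methoxy-bearing methylene and place the amino group trans to the acetyl group, the geometry the diene needs.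

Step 14
Reactants: 22 (3Z)-4-(dimethylamino)-3-methoxybut-3-en-2-one
Product: 24 (1Z)-3-[(tert-butyldimethylsilyl)oxy]-2-methoxy-N,N-dimethylbuta-1,3-dien-1-amine, via potassium dienolate 23 (not isolated)
Conditions: KN(SiMe3)2, THF, −78 °C; then TBSCl, −78 °C to rt
Reagents that add atoms: tert-butyldimethylsilyl chloride (TBSCl), CC(C)(C)[Si](C)(C)Cl
Why: Deprotonation of the methyl ketone of the vinylogous amide and O-silylation of the dienolate is the standard preparation of 1-amino-3-siloxybutadienes and leaves the enamine geometry unchanged.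

Step 15
Reactants: 20 2-ethynyl-3,8-dimethoxy-5-(methoxymethoxy)-7-(3-methylbut-2-en-1-yloxy)-4H-chromen-4-one; 24 (1Z)-3-[(tert-butyldimethylsilyl)oxy]-2-methoxy-N,N-dimethylbuta-1,3-dien-1-amine
Product: 26 2-[4-(tert-butyldimethylsilyloxy)-3-methoxyphenyl]-3,8-dimethoxy-5-(methoxymethoxy)-7-(3-methylbut-2-en-1-yloxy)-4H-chromen-4-one, via aminocyclohexadiene 25 (not isolated)
Conditions: 24 (2 equiv), PhMe, 80 °C; then silica gel, CH2Cl2, rt
Reagents that add atoms: none
Why: Proposed new method: the diene HOMO, raised by the amino and two oxygen donors, is largest at the CH2 terminus, and the alkyne LUMO, lowered through C2=C3–C4=O of ring C, is largest at the terminal carbon, so a concerted but asynchronous [4+2] cycloaddition should join CH2 to the terminal alkyne carbon (C5'–C6') and the amino-bearing carbon to the internal one (C1'–C2'). Ring B therefore closes as a six-membered carbocycle by intermolecular cycloaddition in which both ring bonds form in one step, giving the 1,4-cyclohexadiene 25. In 25 the C–N bond is doubly allylic and flanked by the enol ether, so mild acid (silica gel) should ionise it and loss of a proton from the opposite CH2 expels dimethylamine and leaves the aromatic silyl ether 26. The closest known reaction type is the cycloaddition of 1-amino-3-siloxy- and 1-methoxy-3-siloxybutadienes with alkynyl ketones and alkynoates followed by loss of amine or methanol to para-oxygenated arenes; new here are the 2-methoxy group on the diene and a dienophile activated only vinylogously. The single new stereocentre, the amino-bearing carbon of 25, is formed racemic and disappears on aromatisation, so no stereocontrol is needed. The selectivity required is regiochemical (silyloxy para and methoxy meta to C1'), secured by the matched polarisation above, and chemoselective, secured because C2=C3 of ring C is tetrasubstituted and donor-substituted and the prenyl alkene is unactivated.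

Step 16
Reactants: 26 2-[4-(tert-butyldimethylsilyloxy)-3-methoxyphenyl]-3,8-dimethoxy-5-(methoxymethoxy)-7-(3-methylbut-2-en-1-yloxy)-4H-chromen-4-one
Product: 28 5-hydroxy-2-(4-hydroxy-3-methoxyphenyl)-3,8-dimethoxy-7-(3-methylbut-2-en-1-yloxy)-4H-chromen-4-one, via phenol 27 (not isolated)
Conditions: Bu4NF, THF, 0 °C; then 2 M HCl, MeOH, rt to 40 °C
Reagents that add atoms: none
Why: Fluoride cleaves the aryl silyl ether and acidic methanol then transacetalises the MOM group, which is unusually labile because it sits peri to C4=O, so brief exposure to dilute acid should spare the prenyl ether.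

**Compound list**

1 | methyl 3,5-dihydroxy-4-methoxybenzoate | COC(=O)c1cc(O)c(OC)c(O)c1 | starting material
2 | methyl 3,5-bis(benzyloxy)-4-methoxybenzoate | COC(=O)c1cc(OCc2ccccc2)c(OC)c(OCc2ccccc2)c1 | intermediate
3 | [3,5-bis(benzyloxy)-4-methoxyphenyl]methanol | OCc1cc(OCc2ccccc2)c(OC)c(OCc2ccccc2)c1 | intermediate
4 | 3,5-bis(benzyloxy)-4-methoxybenzaldehyde | O=Cc1cc(OCc2ccccc2)c(OC)c(OCc2ccccc2)c1 | intermediate
5 | 3,5-bis(benzyloxy)-4-methoxyphenyl formate | O=COc1cc(OCc2ccccc2)c(OC)c(OCc2ccccc2)c1 | intermediate
6 | 3,5-bis(benzyloxy)-4-methoxyphenol | Oc1cc(OCc2ccccc2)c(OC)c(OCc2ccccc2)c1 | intermediate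
7 | 1,3-bis(benzyloxy)-2-methoxy-5-(methoxymethoxy)benzene | COCOc1cc(OCc2ccccc2)c(OC)c(OCc2ccccc2)c1 | intermediate
8 | N,2-dimethoxy-N-methylacetamide | COCC(=O)N(C)OC | starting material
9 | [2,4-bis(benzyloxy)-3-methoxy-6-(methoxymethoxy)phenyl]lithium | [Li]c1c(OCOC)cc(OCc2ccccc2)c(OC)c1OCc1ccccc1 | intermediate
10 | 1-[2,4-bis(benzyloxy)-3-methoxy-6-(methoxymethoxy)phenyl]-2-methoxyethan-1-one | COCC(=O)c1c(OCOC)cc(OCc2ccccc2)c(OC)c1OCc1ccccc1 | intermediate
11 | 1-[2,4-dihydroxy-3-methoxy-6-(methoxymethoxy)phenyl]-2-methoxyethan-1-one | COCC(=O)c1c(OCOC)cc(O)c(OC)c1O | intermediate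
12 | 1-[2-hydroxy-3-methoxy-6-(methoxymethoxy)-4-(3-methylbut-2-en-1-yloxy)phenyl]-2-methoxyethan-1-one | COCC(=O)c1c(OCOC)cc(OCC=C(C)C)c(OC)c1O | intermediate
13 | N,N-dimethylformamide dimethyl acetal | COC(OC)N(C)C | starting material
14 | (2Z)-3-(dimethylamino)-1-[2-hydroxy-3-methoxy-6-(methoxymethoxy)-4-(3-methylbut-2-en-1-yloxy)phenyl]-2-methoxyprop-2-en-1-one | CN(C)/C=C(\OC)C(=O)c1c(OCOC)cc(OCC=C(C)C)c(OC)c1O | intermediate
15 | 3,8-dimethoxy-5-(methoxymethoxy)-7-(3-methylbut-2-en-1-yloxy)-4H-chromen-4-one | COCOc1cc(OCC=C(C)C)c(OC)c2occ(OC)c(=O)c12 | intermediate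
16 | chloro[3,8-dimethoxy-5-(methoxymethoxy)-7-(3-methylbut-2-en-1-yloxy)-4-oxo-4H-chromen-2-yl]zinc | COCOc1cc(OCC=C(C)C)c(OC)c2oc([Zn]Cl)c(OC)c(=O)c12 | intermediate
17 | 2-iodo-3,8-dimethoxy-5-(methoxymethoxy)-7-(3-methylbut-2-en-1-yloxy)-4H-chromen-4-one | COCOc1cc(OCC=C(C)C)c(OC)c2oc(I)c(OC)c(=O)c12 | intermediate
18 | trimethylsilylacetylene | C#C[Si](C)(C)C | starting material
19 | 3,8-dimethoxy-5-(methoxymethoxy)-7-(3-methylbut-2-en-1-yloxy)-2-[(trimethylsilyl)ethynyl]-4H-chromen-4-one | COCOc1cc(OCC=C(C)C)c(OC)c2oc(C#C[Si](C)(C)C)c(OC)c(=O)c12 | intermediate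
20 | 2-ethynyl-3,8-dimethoxy-5-(methoxymethoxy)-7-(3-methylbut-2-en-1-yloxy)-4H-chromen-4-one | C#Cc1oc2c(OC)c(OCC=C(C)C)cc(OCOC)c2c(=O)c1OC | intermediate
21 | methoxyacetone | COCC(C)=O | starting material
22 | (3Z)-4-(dimethylamino)-3-methoxybut-3-en-2-one | CN(C)/C=C(\OC)C(C)=O | intermediate
23 | potassium (3Z)-4-(dimethylamino)-3-methoxybuta-1,3-dien-2-olate | CN(C)/C=C(\OC)C(=C)[O-].[K+] | intermediate
24 | (1Z)-3-[(tert-butyldimethylsilyl)oxy]-2-methoxy-N,N-dimethylbuta-1,3-dien-1-amine | CN(C)/C=C(\OC)C(=C)O[Si](C)(C)C(C)(C)C | intermediate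
25 | 2-[4-(tert-butyldimethylsilyloxy)-6-(dimethylamino)-5-methoxycyclohexa-1,4-dien-1-yl]-3,8-dimethoxy-5-(methoxymethoxy)-7-(3-methylbut-2-en-1-yloxy)-4H-chromen-4-one (racemic) | COCOc1cc(OCC=C(C)C)c(OC)c2oc(C3=CCC(O[Si](C)(C)C(C)(C)C)=C(OC)C3N(C)C)c(OC)c(=O)c12 | intermediate
26 | 2-[4-(tert-butyldimethylsilyloxy)-3-methoxyphenyl]-3,8-dimethoxy-5-(methoxymethoxy)-7-(3-methylbut-2-en-1-yloxy)-4H-chromen-4-one | COc1cc(-c2oc3c(OC)c(OCC=C(C)C)cc(OCOC)c3c(=O)c2OC)ccc1O[Si](C)(C)C(C)(C)C | intermediate
27 | 2-(4-hydroxy-3-methoxyphenyl)-3,8-dimethoxy-5-(methoxymethoxy)-7-(3-methylbut-2-en-1-yloxy)-4H-chromen-4-one | COc1cc(-c2oc3c(OC)c(OCC=C(C)C)cc(OCOC)c3c(=O)c2OC)ccc1O | intermediate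
28 | 5-hydroxy-2-(4-hydroxy-3-methoxyphenyl)-3,8-dimethoxy-7-(3-methylbut-2-en-1-yloxy)-4H-chromen-4-one (5,4'-dihydroxy-3,8,3'-trimethoxy-7-prenyloxyflavone) | COc1cc(-c2oc3c(OC)c(OCC=C(C)C)cc(O)c3c(=O)c2OC)ccc1O | target

**Step count and risks**

Total step count: 16. Longest linear sequence: 14 steps (steps 1–12, 15 and 16); the diene branch is 2 steps (13 and 14).

Steps most likely to fail:

Step 15. The alkyne is activated only vinylogously, so the cycloaddition may be slow enough that hydrolysis or thermal decay of the aminodiene, open-chain conjugate addition without ring closure, or addition of prematurely released dimethylamine to unreacted alkyne takes over. The fallback gives up the ring B construction and brings ring B in intact by known cross-coupling chemistry. It sets out from chromone 15, which is zincated to 16 exactly as in step 10. Negishi coupling of 16 with tert-butyl(4-iodo-2-methoxyphenoxy)dimethylsilane F1 (made from purchased 4-iodo-2-methoxyphenol with TBSCl and imidazole in DMF) under Pd(PPh3)4 in THF at 50 °C should give the flavone directly. The fallback comes back to the route at compound 26.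

Step 12. During desilylation the electrophilic enyne may take up fluoride, acetate or another nucleophile at the alkyne terminus or at C2, or the freed terminal alkyne may oligomerise. The fallback avoids a silyl alkyne altogether: it sets out from iodide 17 and uses a Stille coupling with purchased tributyl(ethynyl)stannane (Pd(PPh3)4, PhMe, 60 °C), which installs the free ethynyl group under neutral conditions. It comes back to the route at compound 20 and makes no new compound.

Step 6. n-BuLi may deprotonate the benzylic CH2 of a benzyl ether (followed by Wittig rearrangement) in competition with ring lithiation, or the hindered aryllithium may enolise the amide instead of adding to it. The fallback replaces C–H deprotonation by halogen–metal exchange. It sets out from compound 7, which is brominated with N-bromosuccinimide in MeCN at 0 °C at the only free ring position type to give 1,3-bis(benzyloxy)-4-bromo-2-methoxy-5-(methoxymethoxy)benzene F2. Bromine–lithium exchange with n-BuLi in THF at −78 °C, faster than any deprotonation, gives aryllithium 9, which is acylated with amide 8 as before. The fallback comes back to the route at compound 10.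

**Further compounds**

F1 | step 15 | tert-butyl(4-iodo-2-methoxyphenoxy)dimethylsilane | COc1cc(I)ccc1O[Si](C)(C)C(C)(C)C
F0 | step 12 | none | none
F2 | step 6 | 1,3-bis(benzyloxy)-4-bromo-2-methoxy-5-(methoxymethoxy)benzene | COCOc1cc(OCc2ccccc2)c(OC)c(OCc2ccccc2)c1Br
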